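**Retrosynthetic overview**
1. Target acid ⇒ ethyl ester ⇒ C8′–C9′ alkenyl–alkenyl (Negishi) disconnection into a ring-bearing terminal alkyne and (1E,4Z)-1-iodohepta-1,4-diene (two steps from leaf alcohol). The autoxidisable triene is attached only after all O2 chemistry is finished.
2. The 1,2-dioxolane (the only ring) is cut at both C–O bonds as in the presumed biosynthesis. C3–O is cut by retro 5-exo peroxa-Michael addition (5-hydroperoxy-2-enoate). C5–O is cut by retro O2 capture at the tertiary C5 radical of an achiral skipped 2,5-dienoate, so both ring oxygens come from one O2.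
3. Stereochemistry: C5 is made racemic and a chiral bifunctional iminophosphorane fixes C3 as R in both enantiomers (stereodivergent cyclisation). The trans (3R,5S) ester is then separated from the cis (3R,5R) ester on silica gel.
4. Skipped dienoate ⇒ C4–C5 alkenyl–allyl coupling of 1,9-decadiyne (α-hydroalumination of one alkyne) with ethyl (2E)-4-bromo-3-methylbut-2-enoate.
5. Ring order: one ring, closed in step 3.

Assumption: one enantiomer of catalyst A (defined in step 3) delivers the peroxide to the enoate face that gives 3R; that enantiomer is assigned by experiment (either can be made from the corresponding tert-leucine).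
Assumption: the bromo ester is bought as a catalogue compound (it is the NBS bromination product of ethyl 3-methylbut-2-enoate) and used as the pure E isomer.

Step 1
Reactants: 1 deca-1,9-diyne; 2 ethyl (2E)-4-bromo-3-methylbut-2-enoate
Product: 4 ethyl (2E)-3-methyl-5-methylidenetridec-2-en-12-ynoate, via alkenylalane 3 (not isolated)
Conditions: 1 (3 equiv), DIBAL-H (1.0 equiv), Ni(dppp)Cl2 (3 mol %, dppp = 1,3-bis(diphenylphosphino)propane), THF, 0 to 22 °C, 2 h; then 2 (0.9 equiv), Pd(PPh3)4 (5 mol %), 22 °C, 12 h; excess 1 recovered by distillation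
Reagents that add atoms: none
Why: Nickel-catalysed α-selective (Markovnikov) hydroalumination puts aluminium on the internal alkyne carbon, and the alkenylalane then undergoes a Negishi-type alkenyl–allyl coupling under zerovalent palladium at the unhindered CH2 terminus of the π-allyl with retention of the E-enoate; the threefold excess of diyne holds the reaction at the mono stage and no stereocentre is formed.

Step 2
Reactants: 4 ethyl (2E)-3-methyl-5-methylidenetridec-2-en-12-ynoate
Product: 5 ethyl (2E)-3,5-dimethyl-5-[(triethylsilyl)peroxy]tridec-2-en-12-ynoate (racemic)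
Conditions: Co(thd)2 (10 mol %, thd = 2,2,6,6-tetramethylheptane-3,5-dionate), Et3SiH (2.5 equiv), O2 (1 atm), ClCH2CH2Cl, 22 °C, 3 h
Reagents that add atoms: dioxygen O=O; triethylsilane CC[SiH](CC)CC
Why: In this Mukaiyama–Isayama hydroperoxysilylation, cobalt hydride transfers an H atom to the electron-rich 1,1-disubstituted alkene (faster than to the β,β-disubstituted enoate or the alkyne), creating the C5 methyl group and the tertiary C5 radical, which captures O2 as in the presumed dioxygenation of the branched polyketide olefin; C5 is deliberately formed racemic.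

Step 3
Reactants: 5 ethyl (2E)-3,5-dimethyl-5-[(triethylsilyl)peroxy]tridec-2-en-12-ynoate
Product: 7 ethyl 2-[(3R,5S)-3,5-dimethyl-5-(oct-7-yn-1-yl)-1,2-dioxolan-3-yl]acetate, via hydroperoxide 6 (not isolated)
Conditions: (a) HCl (5 mol %), MeOH, 0 °C, 20 min; solid NaHCO3, filter, evaporate with toluene; (b) catalyst A (10 mol %, the enantiomer that gives the 3R product) = 1-[3,5-bis(trifluoromethyl)phenyl]-3-[3,3-dimethyl-1-{[tris(4-methoxyphenyl)-λ5-phosphanylidene]amino}butan-2-yl]urea, toluene, 4 Å sieves, −20 °C, 48 h; SiO2 chromatography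
Reagents that add atoms: none
Why: Proposed new method: after acid methanolysis of the O–Si bond, the superbasic iminophosphorane deprotonates the hydroperoxide (far more acidic than the alcohols such catalysts already cyclise), the urea N–H bonds (a urea because a thiourea could be oxidised) bind the ester carbonyl, and the chiral ion pair closes the ring by the biosynthetic 5-exo peroxa-Michael addition on one enoate face, so C3 becomes R in both enantiomers of 6 because C5 (methyl versus n-alkyl, remote from the binding site) exerts almost no bias; (5S)-6 therefore gives trans-7 while the 5R half ends in the cis series and is removed on silica gel (stereodivergent reaction on a racemic mixture, at most 50 % yield), the enolate is protonated by further hydroperoxide faster than it can attack the O–O bond, and the closest known reaction types are the amine/fluoroalcohol-promoted racemic peroxa-Michael closure of hydroperoxy enoates and the bifunctional-iminophosphorane-catalysed enantioselective intramolecular oxa-Michael addition of alcohols to unactivated α,β-unsaturated esters.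

Step 4
Reactants: 8 (3Z)-hex-3-en-1-ol
Product: 9 (3Z)-hex-3-enal
Conditions: IBX (1.3 equiv), DMSO, 22 °C, 2 h; pentane extraction, used at once
Reagents that add atoms: none
Why: IBX oxidation stops at the aldehyde under neutral conditions, so the β,γ-Z-alkene neither moves into conjugation nor isomerises.

Step 5
Reactants: 9 (3Z)-hex-3-enal
Product: 10 (1E,4Z)-1-iodohepta-1,4-diene
Conditions: CrCl2 (6 equiv), CHI3 (2 equiv), THF–1,4-dioxane (1:6), 0 to 22 °C, 6 h
Reagents that add atoms: iodoform IC(I)I
Why: In the Takai olefination the geminal dichromium reagent from CHI3 and CrCl2 adds to the aldehyde and eliminates to the E-vinyl iodide (dioxane raises E:Z) under non-basic conditions that leave the skipped Z-alkene in place.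

Step 6
Reactants: 7 ethyl 2-[(3R,5S)-3,5-dimethyl-5-(oct-7-yn-1-yl)-1,2-dioxolan-3-yl]acetate; 10 (1E,4Z)-1-iodohepta-1,4-diene
Product: 13 ethyl 2-[(3R,5S)-3,5-dimethyl-5-[(7E,9E,12Z)-pentadeca-7,9,12-trien-1-yl]-1,2-dioxolan-3-yl]acetate, via alkenylzirconocene 11 (not isolated), via alkenylzinc chloride 12 (not isolated)
Conditions: Cp2Zr(H)Cl (1.2 equiv), THF, 0 to 22 °C, 30 min, dark; ZnCl2 (1.2 equiv), 0 °C; then 10 (1.1 equiv), Pd(PPh3)4 (5 mol %), 22 °C, 4 h
Reagents that add atoms: none
Why: Syn, terminal hydrozirconation gives the E-alkenylzirconocene, zirconium-to-zinc transmetalation and Negishi coupling join both alkenyl partners with retention to give the 7E,9E-diene beside the untouched 12Z-alkene; the hindered di-tertiary dialkyl peroxide and the ester survive these fast, mild reactions and the two quaternary stereocentres cannot epimerise.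

Step 7
Reactants: 13 ethyl 2-[(3R,5S)-3,5-dimethyl-5-[(7E,9E,12Z)-pentadeca-7,9,12-trien-1-yl]-1,2-dioxolan-3-yl]acetate
Product: 14 2-[(3R,5S)-3,5-dimethyl-5-[(7E,9E,12Z)-pentadeca-7,9,12-trien-1-yl]-1,2-dioxolan-3-yl]acetic acid (target)
Conditions: LiOH (4 equiv), THF–EtOH–H2O (3:1:1), argon, 0 to 22 °C, 12 h; then 1 M HCl to pH 4, 0 °C
Reagents that add atoms: lithium hydroxide [Li+].[OH-]
Why: Ester saponification is safe here because the peroxide carbons carry no hydrogen (no Kornblum–DeLaMare cleavage), retro-Michael opening of the carboxylate is negligible at this temperature, and the triene is inert to aqueous base, so both stereocentres and all three alkene geometries are kept.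

**Compound list**
1 | deca-1,9-diyne | C#CCCCCCCC#C | starting material
2 | ethyl (2E)-4-bromo-3-methylbut-2-enoate | CCOC(=O)/C=C(\C)CBr | starting material
3 | (dec-1-en-9-yn-2-yl)bis(2-methylpropyl)aluminium | C=C(CCCCCCC#C)[Al](CC(C)C)CC(C)C | intermediate
4 | ethyl (2E)-3-methyl-5-methylidenetridec-2-en-12-ynoate | CCOC(=O)/C=C(\C)CC(=C)CCCCCCC#C | intermediate
5 | ethyl (2E)-3,5-dimethyl-5-[(triethylsilyl)peroxy]tridec-2-en-12-ynoate, racemic at C5 | CCOC(=O)/C=C(\C)CC(C)(CCCCCCC#C)OO[Si](CC)(CC)CC | intermediate
6 | ethyl (2E)-5-hydroperoxy-3,5-dimethyltridec-2-en-12-ynoate, racemic at C5 | CCOC(=O)/C=C(\C)CC(C)(CCCCCCC#C)OO | intermediate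
7 | ethyl 2-[(3R,5S)-3,5-dimethyl-5-(oct-7-yn-1-yl)-1,2-dioxolan-3-yl]acetate (ring methyls trans) | C#CCCCCCC[C@@]1(C)C[C@](C)(CC(=O)OCC)OO1 | intermediate
8 | (3Z)-hex-3-en-1-ol | CC/C=C\CCO | starting material
9 | (3Z)-hex-3-enal | CC/C=C\CC=O | intermediate
10 | (1E,4Z)-1-iodohepta-1,4-diene | CC/C=C\C/C=C/I | intermediate
11 | chlorobis(cyclopentadienyl)[(1E)-8-{(3S,5R)-5-(2-ethoxy-2-oxoethyl)-3,5-dimethyl-1,2-dioxolan-3-yl}oct-1-en-1-yl]zirconium (same ring configuration as 7) | Cl[Zr](C1C=CC=C1)(C1C=CC=C1)/C=C/CCCCCC[C@@]2(C)C[C@](C)(CC(=O)OCC)OO2 | intermediate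
12 | corresponding (1E)-alkenylzinc chloride (same ring configuration as 7) | Cl[Zn]/C=C/CCCCCC[C@@]1(C)C[C@](C)(CC(=O)OCC)OO1 | intermediate
13 | ethyl 2-[(3R,5S)-3,5-dimethyl-5-[(7E,9E,12Z)-pentadeca-7,9,12-trien-1-yl]-1,2-dioxolan-3-yl]acetate | CC/C=C\C/C=C/C=C/CCCCCC[C@@]1(C)C[C@](C)(CC(=O)OCC)OO1 | intermediate
14 | 2-[(3R,5S)-3,5-dimethyl-5-[(7E,9E,12Z)-pentadeca-7,9,12-trien-1-yl]-1,2-dioxolan-3-yl]acetic acid | CC/C=C\C/C=C/C=C/CCCCCC[C@@]1(C)C[C@](C)(CC(=O)O)OO1 | target

**Total step count:** 7. **Longest linear sequence:** 5 (steps 1, 2, 3, 6, 7).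

**Three steps most likely to fail**

Step 3 is a new asymmetric ring closure, and the catalyst may be slow on a β,β-disubstituted enoate or poorly face-selective. The fallback runs from 5 back to 7 and replaces catalyst control by resolution. 5 is desilylated as before and 6 is closed with Et2NH in CF3CH2OH at 22 °C, the established racemic conditions. This gives 7 together with its enantiomer ethyl 2-[(3S,5R)-3,5-dimethyl-5-(oct-7-yn-1-yl)-1,2-dioxolan-3-yl]acetate F1. It also gives the two cis esters, ethyl 2-[(3R,5R)-3,5-dimethyl-5-(oct-7-yn-1-yl)-1,2-dioxolan-3-yl]acetate F2 and ethyl 2-[(3S,5S)-3,5-dimethyl-5-(oct-7-yn-1-yl)-1,2-dioxolan-3-yl]acetate F3. Silica gel removes F2 and F3. Preparative supercritical-fluid chromatography on an amylose tris(3,5-dimethylphenylcarbamate) column then separates 7 from F1.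

Step 1 combines a statistical mono-hydroalumination with a one-pot palladium coupling of an alane next to an ester, in the presence of nickel residues. The fallback runs from 3 back to 4. It separates the two metal-catalysed events and moves the coupling from aluminium to boron. 3 is quenched with 2-methoxy-4,4,5,5-tetramethyl-1,3,2-dioxaborolane to give 2-(dec-1-en-9-yn-2-yl)-4,4,5,5-tetramethyl-1,3,2-dioxaborolane F4. F4 is chromatographed free of diyne, bis-adduct and β-isomer. A Suzuki–Miyaura alkenyl–allyl coupling with 2 (Pd(PPh3)4, K3PO4, THF–H2O, 50 °C) then gives 4.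

Step 6 exposes the O–O bond and the ester to the oxophilic, hydridic zirconium reagent, and the geometric purity of the diene is at stake. The fallback runs from 7 back to 13 and avoids zirconium and zinc. Hydroboration with pinacolborane (1.5 equiv), catalysed by dicyclohexylborane (10 mol %) in THF at 22 °C, gives ethyl 2-[(3R,5S)-3,5-dimethyl-5-[(7E)-8-(4,4,5,5-tetramethyl-1,3,2-dioxaborolan-2-yl)oct-7-en-1-yl]-1,2-dioxolan-3-yl]acetate F5. F5 is stable and can be purified to a single alkene isomer. A Suzuki–Miyaura coupling with 10 (Pd(dppf)Cl2, dppf = 1,1′-bis(diphenylphosphino)ferrocene, K3PO4, THF–H2O, 22 °C) gives 13.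

**Further compounds**
F1 | step 3 | ethyl 2-[(3S,5R)-3,5-dimethyl-5-(oct-7-yn-1-yl)-1,2-dioxolan-3-yl]acetate | C#CCCCCCC[C@]1(C)C[C@@](C)(CC(=O)OCC)OO1
F2 | step 3 | ethyl 2-[(3R,5R)-3,5-dimethyl-5-(oct-7-yn-1-yl)-1,2-dioxolan-3-yl]acetate | C#CCCCCCC[C@]1(C)C[C@](C)(CC(=O)OCC)OO1
F3 | step 3 | ethyl 2-[(3S,5S)-3,5-dimethyl-5-(oct-7-yn-1-yl)-1,2-dioxolan-3-yl]acetate | C#CCCCCCC[C@@]1(C)C[C@@](C)(CC(=O)OCC)OO1
F4 | step 1 | 2-(dec-1-en-9-yn-2-yl)-4,4,5,5-tetramethyl-1,3,2-dioxaborolane | C=C(CCCCCCC#C)B1OC(C)(C)C(C)(C)O1
F5 | step 6 | ethyl 2-[(3R,5S)-3,5-dimethyl-5-[(7E)-8-(4,4,5,5-tetramethyl-1,3,2-dioxaborolan-2-yl)oct-7-en-1-yl]-1,2-dioxolan-3-yl]acetate | CC1(C)OB(/C=C/CCCCCC[C@@]2(C)C[C@](C)(CC(=O)OCC)OO2)OC1(C)C
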